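## The problem

Target 26 is a linear assembly: a 2-alkyl-6-methyl-1,4-benzoquinone, a methylene, an E-trisubstituted alkene, a ketone, a cyclopentane with two adjacent quaternary ring carbons, and a prenyl ketone. Apart from the quinone there is one carbocycle, so the task is chain construction on both sides of a small ring, not ring fusion. The two quaternary carbons (both R, methyl groups cis) are the only stereocentres. Nothing else in the molecule can set or repair them, so they must be made together; once made they cannot epimerise because neither bears hydrogen. A cis-fused bicyclo[3.3.0]octane enforces their cis relationship, and breaking the mirror symmetry of such a bicycle can supply the absolute configuration. The two ring substituents differ by one carbon (C=O directly on one ring carbon, CH2–C=O on the other), so one bond of a fused precursor must be cut into a one-carbon and a two-carbon stub. Both ketones are β,γ-unsaturated and the quinone is an oxidant and an electrophile, so acid, base, nucleophiles and reductants all threaten the finished chain. The enabling feature is the quinone pattern: C-1 (the carbonyl between chain-bearing C-2 and methyl-bearing C-6) can be one CO, C-4/C-5/C-6 with the methyl group can be a propenyl(methoxy)carbene ligand, and C-2/C-3 can be a terminal alkyne at the end of the complete chain.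

## Retrosynthesis

26 ⇒ 25. No skeletal bond is cut; the quinone is traced to 4-methoxyphenol 25. Carrying a quinone or free hydroquinone through C–C bond formation is ruled out by its redox and Michael reactivity. The forward step must be a fast oxidative demethylation that leaves two β,γ-enones and two trisubstituted alkenes alone.

25 ⇒ 18 + 23. Three ring bonds are cut: C-3–C-4, C-1–C-2 and C-1–C-6 of the future quinone. The ring divides into the terminal alkyne of 18 (C-2, C-3), the propenyl(methoxy)carbene ligand of 23 (C-4, C-5, C-6 and the methyl group) and one carbonyl ligand of 23 (C-1). The neighbouring cut at the aryl–CH2 bond would need a preformed tetrasubstituted arene with two differentiated oxygens and an allyl–aryl coupling with SN2/SN2′ ambiguity. Cutting inside the ring lets the mechanism dictate the substitution pattern. 18 has no arene and 23 is a four-carbon reagent. The forward reaction must place the chain next to the CO-derived carbon, choose the alkyne over two alkenes and two ketones, and run without acid or base.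

23 ⇒ 19 + 20. The bond from the carbene carbon to the propenyl group is cut, giving alkenyl bromide 19 and Cr(CO)6 20. The forward sequence must keep the alkene geometry.

18 ⇒ 17. No C–C bond is cut; both ketones are traced to secondary alcohols. This postpones the two base-sensitive β,γ-enones to the step before the benzannulation, so all chain C–C bond formation can use basic organometallic reagents. The forward oxidation must be neutral and must not move double bonds.

17 ⇒ 16. The propargylic sp–sp3 bond is cut between an ethynyl nucleophile and primary allylic chloride 16. Cutting on the other side of the alkene (allyl metal plus carbonyl) would give the branched isomer, because such reagents react at their substituted terminus. The forward coupling must occur at the primary carbon and keep the E geometry.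

16 ⇒ 15 ⇒ 13. The chloride is traced to allylic alcohol 15. Then the bonds from the two alkene carbons to the methyl group and to the CH2OH carbon are cut, leaving terminal alkyne 13. A carbonyl olefination would give E/Z mixtures at a trisubstituted alkene; a syn carbometalation fixes the geometry by mechanism. 13 has lost the whole stereodefined alkene.

13 ⇒ 12 ⇒ 11. The bond between the carbinol carbon and the propargyl CH2 is cut to a propargyl nucleophile and lactol 12, a masked hydroxy aldehyde, which is the reduced form of lactone 11. The lactone ties the two arms into one ring and so protects the acid-level carbon and the first carbinol at once.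

11 ⇒ 10 ⇒ 9. The prenyl C=C is cut by retro-metathesis to allyl lactone 10. The carbinol–allyl bond and the lactone C–O bond are then cut to aldehyde acid 9. Direct prenyl addition is avoided because prenyl metals deliver their tertiary terminus; allyl addition has no such ambiguity and the two methyl groups arrive afterwards.

9 ⇒ 8. The aldehyde and carboxyl carbons are reconnected as the C=C of silyl enol ether 8. Cleaving this bond of a bicyclo[3.3.0]octene gives exactly the needed one-carbon aldehyde stub and two-carbon acid stub, already different in oxidation level. A symmetric cleavage such as a diol or diketone would give two equal stubs.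

8 ⇒ 7. The enol ether is traced to meso ketone 7. The forward deprotonation must distinguish two enantiotopic methylene groups, which sets both quaternary centres in an absolute sense.

7 ⇒ 5 ⇒ 4. The missing ring carbonyl is restored: 7 comes from monoketal 5 by deoxygenation and deprotection, and 5 from dione 4.

4 ⇒ 3 ⇒ 1 + 2. Four C–C bonds are cut, those joining each ring-fusion carbon to its two neighbouring CH2 groups. This reveals butane-2,3-dione 1 and two molecules of dimethyl 3-oxoglutarate 2. The ring fusion can only be cis, so the methyl groups are cis from the first step.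

## Roads not taken

Alternative 1: The cut is at the two exocyclic bonds that join the quaternary ring carbons to their side-arm carbons. Forward, dioxinone A2 (as the single enantiomer that leads to A4) and 1,2-dimethylcyclopentene A3 are irradiated to give the cis-anti-cis photoadduct A1. Acetal cleavage and retro-aldol fragmentation would give keto acid A4. Merits: both quaternary carbons and both arms arise in about three steps, and the acetal carbon of A2 directs the face. Weak points for this target: the [2+2] addition joins a tetrasubstituted alkene to a substituted enone carbon, so the facial selectivity on which the absolute configuration rests is uncertain. In addition A4 carries a methyl ketone at the hindered site, and turning it into a prenyl ketone means joining a 2-methylpropenyl group to an enolate carbon, for which no simple alkylation exists. In step count to the core this road is better than the chosen one (about three steps to A4 against six to 9). The chosen plan sets against this ground-state reactions that scale, an aldehyde at the hindered site that accepts a complete allyl unit, and free choice of enantiomer through the amide. A4 could feed the same late benzannulation, so the comparison concerns only the first third of the route.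

Alternative 2: The cut is the ring bond between the two quaternary carbons. Forward, the nine-membered lactone A6 is enolised and silylated and rearranges through a boat transition state to acid A5, with carboxyl and propenyl cis. Merits: both quaternary centres form in one bond-forming event, their cis relationship follows from the pericyclic array, and one secondary carbinol centre (9R in A6 on a boat analysis) relays the absolute configuration. This stereochemical economy is better than the chosen plan's use of a stoichiometric chiral amide of untested selectivity. Weak points: A6 is a medium ring with a Z trisubstituted alkene and is hard to close. The ketene acetal is tetrasubstituted and must form with one geometry. The new bond joins two fully substituted carbons. Downstream, the propenyl group must be oxidised regioselectively at an internal alkene carbon to become the CH2–C=O arm. The chosen plan sets against this a two-step aqueous construction of the quaternary pair and arms that emerge at the right length and oxidation level.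

Alternative 3: The cut is at the two ring bonds from the quaternary carbons to their CH2 neighbours in a six-membered ring. Forward, buta-1,3-diene A8 and 2,3-dimethylmaleic anhydride A9 are heated in a sealed vessel to give meso anhydride A7. Merits: the cheapest start of all, and desymmetrising alcoholysis of cyclic meso anhydrides under cinchona-alkaloid control has stronger precedent than the chiral-amide deprotonation of 7. In that respect this road is better. Weak points: the dienophile is tetrasubstituted and slow. The ring is six-membered and must be cleaved and re-closed with loss of a carbon. Both anhydride carbons are one-carbon stubs at the acid level, so one needs homologation at a neopentyl position. The chosen plan sets against this the correct ring size and a one-carbon/two-carbon pair of arms obtained directly from one ozonolysis.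

Key step: step 16

Assumption on the chemistry: the sense of induction of the chiral lithium amide on 7 cannot be predicted with certainty; the route is written for whichever enantiomer of the amide gives 8.

Remark on the chemistry: the carbinol carbons made in steps 7 and 10 and the lactol carbon of 12 are not controlled; 10–17 are epimer mixtures at these centres, written without descriptors, and all converge in step 14.

## Route

Step 1
Reactants: 1 butane-2,3-dione; 2 dimethyl 3-oxopentanedioate (dimethyl 3-oxoglutarate, 2 equiv)
Product: 3 tetramethyl cis-1,5-dimethyl-3,7-dioxobicyclo[3.3.0]octane-2,4,6,8-tetracarboxylate (largely as its bis-enol; ester-bearing carbons not defined)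
Conditions: aq. NaHCO3 (pH about 8), rt
Reagents that add atoms: none
Why: Weiss–Cook condensation: each oxoglutarate adds through its two α-carbons to the two carbonyl carbons of 1, forming four C–C bonds; only the cis-fused bicycle can close, so both quaternary carbons are created with cis methyl groups in an achiral framework.

Step 2
Reactants: 3 tetramethyl cis-1,5-dimethyl-3,7-dioxobicyclo[3.3.0]octane-2,4,6,8-tetracarboxylate
Product: 4 cis-1,5-dimethylbicyclo[3.3.0]octane-3,7-dione (meso)
Conditions: 1 M HCl, AcOH, reflux
Reagents that add atoms: none
Why: Acid hydrolysis of four β-keto esters followed by decarboxylation; the quaternary ring-fusion carbons cannot epimerise.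

Step 3
Reactants: 4 cis-1,5-dimethylbicyclo[3.3.0]octane-3,7-dione
Product: 5 cis-1,5-dimethylbicyclo[3.3.0]octane-3,7-dione mono(2,2-dimethylpropane-1,3-diyl) ketal
Conditions: 2,2-dimethylpropane-1,3-diol (1 equiv), p-TsOH (cat.), toluene, reflux, Dean–Stark
Reagents that add atoms: 2,2-dimethylpropane-1,3-diol, OCC(C)(C)CO
Why: Acid-catalysed ketalisation with azeotropic water removal, held at one carbonyl by stoichiometry (recovered 4 and bis-ketal are re-equilibrated); the six-membered ketal withstands the hot alkali of step 4.

Step 4
Reactants: 5 cis-1,5-dimethylbicyclo[3.3.0]octane-3,7-dione mono(2,2-dimethylpropane-1,3-diyl) ketal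
Product: 7 cis-1,5-dimethylbicyclo[3.3.0]octan-3-one (meso), via deoxygenated ketal 6 (not isolated)
Conditions: N2H4·H2O, KOH, diethylene glycol, 130 then 200 °C; crude, then 2 M HCl, THF, rt
Reagents that add atoms: water, O
Why: Wolff–Kishner reduction deletes the free carbonyl while the ketal is inert to base; aqueous acid then hydrolyses the ketal, returning a ketone that keeps its mirror plane.

Step 5
Reactants: 7 cis-1,5-dimethylbicyclo[3.3.0]octan-3-one
Product: 8 (1S,5R)-1,5-dimethyl-3-(trimethylsilyloxy)bicyclo[3.3.0]oct-2-ene
Conditions: C2-symmetric bis(1-phenylethyl)amine of the handedness that gives (1S,5R)-8, n-BuLi, Me3SiCl (in situ), THF, −100 °C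
Reagents that add atoms: chlorotrimethylsilane, C[Si](C)(C)Cl
Why: Enantioselective deprotonation of a meso ketone by a C2-symmetric chiral lithium amide with in situ silylation; removing one of two enantiotopic α-methylene protons fixes the absolute configuration of both quaternary carbons at once, and the enol ether cannot racemise.

Step 6
Reactants: 8 (1S,5R)-1,5-dimethyl-3-(trimethylsilyloxy)bicyclo[3.3.0]oct-2-ene
Product: 9 2-[(1R,2R)-2-formyl-1,2-dimethylcyclopentyl]acetic acid
Conditions: O3, CH2Cl2/MeOH, −78 °C; then Me2S, −78 °C to rt; aqueous work-up
Reagents that add atoms: ozone, [O-][O+]=O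
Why: Ozonolysis of a silyl enol ether: the CH terminus becomes the aldehyde and the silyloxy carbon a silyl ester that hydrolyses to the acid on work-up (9 may rest as its cyclic hydroxy-lactone tautomer); Me2S reduces the peroxidic intermediates.

Step 7
Reactants: 9 2-[(1R,2R)-2-formyl-1,2-dimethylcyclopentyl]acetic acid
Product: 10 (4aR,7aR)-4a,7a-dimethyl-1-(prop-2-en-1-yl)-4,4a,5,6,7,7a-hexahydrocyclopenta[c]pyran-3(1H)-one (C-1 epimers)
Conditions: CH2=CHCH2MgBr (3 equiv), THF, −78 to 0 °C; then 2 M HCl, rt
Reagents that add atoms: allylmagnesium bromide, C=CC[Mg]Br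
Why: Grignard addition: the first equivalent gives the inert magnesium carboxylate (opening any lactol form) and further reagent adds to the neopentyl aldehyde; acidification closes the cis-fused six-membered lactone, the new carbinol centre being uncontrolled and later oxidised.

Step 8
Reactants: 10 (4aR,7aR)-4a,7a-dimethyl-1-(prop-2-en-1-yl)-4,4a,5,6,7,7a-hexahydrocyclopenta[c]pyran-3(1H)-one
Product: 11 (4aR,7aR)-4a,7a-dimethyl-1-(3-methylbut-2-en-1-yl)-4,4a,5,6,7,7a-hexahydrocyclopenta[c]pyran-3(1H)-one (C-1 epimers)
Conditions: second-generation Grubbs catalyst (5 mol %), 2-methylbut-2-ene/CH2Cl2, 40 °C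
Reagents that add atoms: 2-methylbut-2-ene, CC=C(C)C
Why: Olefin cross-metathesis of a monosubstituted alkene with a large excess of 2-methylbut-2-ene, the standard conversion of allyl into prenyl; the lactone is inert and the trisubstituted product does not re-enter the cycle.

Step 9
Reactants: 11 (4aR,7aR)-4a,7a-dimethyl-1-(3-methylbut-2-en-1-yl)-4,4a,5,6,7,7a-hexahydrocyclopenta[c]pyran-3(1H)-one
Product: 12 (4aR,7aR)-4a,7a-dimethyl-1-(3-methylbut-2-en-1-yl)octahydrocyclopenta[c]pyran-3-ol (lactol; C-1 and C-3 epimers)
Conditions: i-Bu2AlH, CH2Cl2, −78 °C; aq. potassium sodium tartrate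
Reagents that add atoms: none
Why: Partial hydride reduction of a lactone; the tetrahedral aluminium alkoxide is stable at −78 °C and gives the lactol, a masked hydroxy aldehyde, on work-up.

Step 10
Reactants: 12 (4aR,7aR)-4a,7a-dimethyl-1-(3-methylbut-2-en-1-yl)octahydrocyclopenta[c]pyran-3-ol
Product: 13 1-[(1R,2R)-2-(2-hydroxypent-4-yn-1-yl)-1,2-dimethylcyclopentyl]-4-methylpent-3-en-1-ol (carbinol epimers)
Conditions: HC≡CCH2Br (3 equiv), Zn dust, THF/aq. NH4Cl, 0 °C to rt
Reagents that add atoms: 3-bromoprop-1-yne (propargyl bromide), BrCC#C
Why: Barbier propargylation: allenylzinc bromide formed in situ adds to the open hydroxy-aldehyde form of the lactol through an SE2′ six-membered transition state, giving the homopropargylic alcohol; the new carbinol centre is oxidised in step 14.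

Step 11
Reactants: 13 1-[(1R,2R)-2-(2-hydroxypent-4-yn-1-yl)-1,2-dimethylcyclopentyl]-4-methylpent-3-en-1-ol
Product: 15 (E)-6-[(1R,2R)-2-(1-hydroxy-4-methylpent-3-en-1-yl)-1,2-dimethylcyclopentyl]-3-methylhex-2-ene-1,5-diol (carbinol epimers), via alkenyldimethylalane 14 (not isolated)
Conditions: AlMe3 (5 equiv), Cp2ZrCl2 (0.3 equiv), CH2Cl2, 0 °C to rt; evaporate; n-BuLi, THF/hexane, −78 °C; (CH2O)n, to rt
Reagents that add atoms: trimethylaluminium, C[Al](C)C; formaldehyde (as paraformaldehyde), C=O
Why: Zirconium-catalysed methylalumination of a terminal alkyne (Negishi carboalumination): Me and Al add syn with Al on the terminal carbon, fixing the E geometry; the alanate made with n-BuLi transfers the alkenyl group to formaldehyde with retention, the hydroxyls travelling as aluminium alkoxides and the prenyl alkene being inert.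

Step 12
Reactants: 15 (E)-6-[(1R,2R)-2-(1-hydroxy-4-methylpent-3-en-1-yl)-1,2-dimethylcyclopentyl]-3-methylhex-2-ene-1,5-diol
Product: 16 (E)-6-chloro-1-[(1R,2R)-2-(1-hydroxy-4-methylpent-3-en-1-yl)-1,2-dimethylcyclopentyl]-4-methylhex-4-en-2-ol (carbinol epimers)
Conditions: N-chlorosuccinimide, Me2S, CH2Cl2, −20 to 0 °C
Reagents that add atoms: N-chlorosuccinimide, O=C1CCC(=O)N1Cl
Why: Corey–Kim halogenation: only the allylic alkoxysulfonium ion collapses to the chloride at 0 °C, while those of the two saturated secondary alcohols revert on work-up; neutral conditions preserve the E alkene.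

Step 13
Reactants: 16 (E)-6-chloro-1-[(1R,2R)-2-(1-hydroxy-4-methylpent-3-en-1-yl)-1,2-dimethylcyclopentyl]-4-methylhex-4-en-2-ol
Product: 17 (E)-1-[(1R,2R)-2-(1-hydroxy-4-methylpent-3-en-1-yl)-1,2-dimethylcyclopentyl]-4-methyloct-4-en-7-yn-2-ol (carbinol epimers)
Conditions: HC≡CMgBr (5 equiv), CuCl (10 mol %), THF, 0 to 50 °C
Reagents that add atoms: ethynylmagnesium bromide, C#C[Mg]Br
Why: Copper-catalysed coupling of an alkynyl Grignard reagent with a primary allylic chloride, which occurs at the unsubstituted allylic terminus and keeps the E geometry; excess reagent holds the hydroxyls and the new terminal alkyne as magnesium salts, which guards the skipped enyne against base-induced isomerisation.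

Step 14
Reactants: 17 (E)-1-[(1R,2R)-2-(1-hydroxy-4-methylpent-3-en-1-yl)-1,2-dimethylcyclopentyl]-4-methyloct-4-en-7-yn-2-ol
Product: 18 (E)-1-[(1R,2R)-1,2-dimethyl-2-(4-methylpent-3-enoyl)cyclopentyl]-4-methyloct-4-en-7-yn-2-one
Conditions: Dess–Martin periodinane (3 equiv), NaHCO3, CH2Cl2, 0 °C to rt
Reagents that add atoms: none
Why: Dess–Martin oxidation under buffered, non-basic conditions turns both homoallylic alcohols into β,γ-unsaturated ketones without moving the double bonds or touching the terminal alkyne; all carbinol epimers converge on the single diketone 18.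

Step 15
Reactants: 19 (E)-1-bromoprop-1-ene; 20 chromium hexacarbonyl, Cr(CO)6
Product: 23 pentacarbonyl[(E)-1-methoxybut-2-enylidene]chromium, via (E)-prop-1-enyllithium 21 (not isolated), via lithium acylchromate 22 (not isolated)
Conditions: t-BuLi (2 equiv), Et2O, −78 °C; Cr(CO)6, Et2O, −78 °C to rt; Me3OBF4, CH2Cl2, 0 °C
Reagents that add atoms: trimethyloxonium tetrafluoroborate, C[O+](C)C.F[B-](F)(F)F
Why: Fischer carbene synthesis: bromine–lithium exchange with retention of alkene geometry, addition of the alkenyllithium to a CO ligand of Cr(CO)6 (zerovalent chromium) to give the acylate, and O-methylation by the oxonium salt.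

Step 16
Reactants: 18 (E)-1-[(1R,2R)-1,2-dimethyl-2-(4-methylpent-3-enoyl)cyclopentyl]-4-methyloct-4-en-7-yn-2-one; 23 pentacarbonyl[(E)-1-methoxybut-2-enylidene]chromium (1.5 equiv)
Product: 25 (E)-1-[(1R,2R)-1,2-dimethyl-2-(4-methylpent-3-enoyl)cyclopentyl]-6-(2-hydroxy-5-methoxy-3-methylphenyl)-4-methylhex-4-en-2-one, via tricarbonylchromium arene complex 24 (not isolated)
Conditions: THF (0.3 M), 50 °C, argon, dark; then air, Et2O, rt
Reagents that add atoms: none
Why: Dötz benzannulation, the known [3+2+1] reaction of alkenyl(alkoxy)carbene chromium complexes with terminal alkynes: thermal loss of one cis CO from 23 opens a site at zerovalent chromium, the alkyne of 18 inserts into the chromium–carbene bond to give a vinylcarbene complex, and CO insertion gives a chromium-bound dienylketene. The six-membered ring closes by a six-electron electrocyclisation that joins the ketene carbon to the methyl-bearing alkene carbon, and tautomerisation of the cyclohexadienone gives the phenol as its Cr(CO)3 complex 24, which air frees from the metal. Three ring C–C bonds form: carbene carbon to alkyne CH, internal alkyne carbon to the CO carbon, and CO carbon to the methyl-bearing carbon. No stereocentre is created and the two quaternary carbons lie far from the reacting atoms. The required regiochemistry (chain ortho to the new hydroxyl, H next to the methoxy carbon) follows from insertion of the alkyne with its substituted carbon away from the carbene carbon, a steric preference that is strong for terminal alkynes. Chemoselectivity rests on the carbene reacting with the alkyne much faster than with trisubstituted alkenes or ketones under neutral conditions at 50 °C. The E geometry of the chain alkene keeps the nearer ketone from reaching the vinylcarbene intramolecularly.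

Step 17
Reactants: 25 (E)-1-[(1R,2R)-1,2-dimethyl-2-(4-methylpent-3-enoyl)cyclopentyl]-6-(2-hydroxy-5-methoxy-3-methylphenyl)-4-methylhex-4-en-2-one
Product: 26 2-{(E)-6-[(1R,2R)-1,2-dimethyl-2-(4-methylpent-3-enoyl)cyclopentyl]-3-methyl-5-oxohex-2-en-1-yl}-6-methylcyclohexa-2,5-diene-1,4-dione
Conditions: (NH4)2Ce(NO3)6 (2.5 equiv), MeCN/H2O, 0 °C, minutes
Reagents that add atoms: water, O
Why: Oxidative demethylation of a 4-methoxyphenol by two equivalents of the one-electron oxidant (tetravalent cerium): the aryloxy cation is captured by water at the methoxy-bearing carbon and loses methanol to give the 1,4-quinone, faster at 0 °C than acid-induced changes in the chain.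

## Compound list

1 | butane-2,3-dione | CC(=O)C(C)=O | starting material
2 | dimethyl 3-oxopentanedioate (dimethyl 3-oxoglutarate) | COC(=O)CC(=O)CC(=O)OC | starting material
3 | tetramethyl cis-1,5-dimethyl-3,7-dioxobicyclo[3.3.0]octane-2,4,6,8-tetracarboxylate | O=C1C(C(=O)OC)[C@]2(C)C(C(=O)OC)C(=O)C(C(=O)OC)[C@]2(C)C1C(=O)OC | intermediate
4 | cis-1,5-dimethylbicyclo[3.3.0]octane-3,7-dione | O=C1C[C@]2(C)CC(=O)C[C@]2(C)C1 | intermediate
5 | cis-1,5-dimethylbicyclo[3.3.0]octane-3,7-dione mono(2,2-dimethylpropane-1,3-diyl) ketal | O=C1C[C@]2(C)CC3(OCC(C)(C)CO3)C[C@]2(C)C1 | intermediate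
6 | cis-1,5-dimethylbicyclo[3.3.0]octan-3-one 2,2-dimethylpropane-1,3-diyl ketal | CC1(C)COC2(C[C@]3(C)CCC[C@]3(C)C2)OC1 | intermediate
7 | cis-1,5-dimethylbicyclo[3.3.0]octan-3-one (meso) | O=C1C[C@]2(C)CCC[C@]2(C)C1 | intermediate
8 | (1S,5R)-1,5-dimethyl-3-(trimethylsilyloxy)bicyclo[3.3.0]oct-2-ene | C[Si](C)(C)OC1=C[C@]2(C)CCC[C@]2(C)C1 | intermediate
9 | 2-[(1R,2R)-2-formyl-1,2-dimethylcyclopentyl]acetic acid | O=C[C@]1(C)CCC[C@]1(C)CC(=O)O | intermediate
10 | (4aR,7aR)-4a,7a-dimethyl-1-(prop-2-en-1-yl)-4,4a,5,6,7,7a-hexahydrocyclopenta[c]pyran-3(1H)-one, C-1 epimers | O=C1C[C@@]2(C)CCC[C@@]2(C)C(CC=C)O1 | intermediate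
11 | (4aR,7aR)-4a,7a-dimethyl-1-(3-methylbut-2-en-1-yl)-4,4a,5,6,7,7a-hexahydrocyclopenta[c]pyran-3(1H)-one, C-1 epimers | O=C1C[C@@]2(C)CCC[C@@]2(C)C(CC=C(C)C)O1 | intermediate
12 | (4aR,7aR)-4a,7a-dimethyl-1-(3-methylbut-2-en-1-yl)octahydrocyclopenta[c]pyran-3-ol, C-1 and C-3 epimers | OC1C[C@@]2(C)CCC[C@@]2(C)C(CC=C(C)C)O1 | intermediate
13 | 1-[(1R,2R)-2-(2-hydroxypent-4-yn-1-yl)-1,2-dimethylcyclopentyl]-4-methylpent-3-en-1-ol, carbinol epimers | CC(C)=CCC(O)[C@]1(C)CCC[C@]1(C)CC(O)CC#C | intermediate
14 | (E)-alkenyldimethylalane from 13, both hydroxyls as dimethylaluminium alkoxides | CC(C)=CCC(O[Al](C)C)[C@]1(C)CCC[C@]1(C)CC(O[Al](C)C)C/C(C)=C/[Al](C)C | intermediate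
15 | (E)-6-[(1R,2R)-2-(1-hydroxy-4-methylpent-3-en-1-yl)-1,2-dimethylcyclopentyl]-3-methylhex-2-ene-1,5-diol, carbinol epimers | CC(C)=CCC(O)[C@]1(C)CCC[C@]1(C)CC(O)C/C(C)=C/CO | intermediate
16 | (E)-6-chloro-1-[(1R,2R)-2-(1-hydroxy-4-methylpent-3-en-1-yl)-1,2-dimethylcyclopentyl]-4-methylhex-4-en-2-ol, carbinol epimers | CC(C)=CCC(O)[C@]1(C)CCC[C@]1(C)CC(O)C/C(C)=C/CCl | intermediate
17 | (E)-1-[(1R,2R)-2-(1-hydroxy-4-methylpent-3-en-1-yl)-1,2-dimethylcyclopentyl]-4-methyloct-4-en-7-yn-2-ol, carbinol epimers | CC(C)=CCC(O)[C@]1(C)CCC[C@]1(C)CC(O)C/C(C)=C/CC#C | intermediate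
18 | (E)-1-[(1R,2R)-1,2-dimethyl-2-(4-methylpent-3-enoyl)cyclopentyl]-4-methyloct-4-en-7-yn-2-one | CC(C)=CCC(=O)[C@]1(C)CCC[C@]1(C)CC(=O)C/C(C)=C/CC#C | intermediate
19 | (E)-1-bromoprop-1-ene | C/C=C/Br | starting material
20 | chromium hexacarbonyl, Cr(CO)6 | O=C=[Cr](=C=O)(=C=O)(=C=O)(=C=O)=C=O | starting material
21 | (E)-prop-1-enyllithium | C/C=C/[Li] | intermediate
22 | lithium pentacarbonyl[(E)-1-oxidobut-2-enylidene]chromate | C/C=C/C([O-])=[Cr](=C=O)(=C=O)(=C=O)(=C=O)=C=O.[Li+] | intermediate
23 | pentacarbonyl[(E)-1-methoxybut-2-enylidene]chromium | C/C=C/C(OC)=[Cr](=C=O)(=C=O)(=C=O)(=C=O)=C=O | intermediate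
24 | tricarbonyl(η6-arene)chromium complex of 25 (metal fragment written dot-separated) | CC(C)=CCC(=O)[C@]1(C)CCC[C@]1(C)CC(=O)C/C(C)=C/Cc1cc(OC)cc(C)c1O.[Cr](=C=O)(=C=O)=C=O | intermediate
25 | (E)-1-[(1R,2R)-1,2-dimethyl-2-(4-methylpent-3-enoyl)cyclopentyl]-6-(2-hydroxy-5-methoxy-3-methylphenyl)-4-methylhex-4-en-2-one | CC(C)=CCC(=O)[C@]1(C)CCC[C@]1(C)CC(=O)C/C(C)=C/Cc1cc(OC)cc(C)c1O | intermediate
26 | 2-{(E)-6-[(1R,2R)-1,2-dimethyl-2-(4-methylpent-3-enoyl)cyclopentyl]-3-methyl-5-oxohex-2-en-1-yl}-6-methylcyclohexa-2,5-diene-1,4-dione | CC(C)=CCC(=O)[C@]1(C)CCC[C@]1(C)CC(=O)C/C(C)=C/CC1=CC(=O)C=C(C)C1=O | target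

## Step count and least certain steps

Total step count: 17. Longest linear sequence: 16 steps (steps 1–14, 16 and 17); step 15 is a one-step branch.

Step 16 (key step). The most likely failure is diversion of the vinylketene before electrocyclisation (cyclobutenone or furan formation, or insertion of a second alkyne at high alkyne concentration), together with oxidative loss of the electron-rich phenol during demetalation. The fallback gives up the ring construction and attaches a preformed arene; it sets out from 16 and comes back at 26. 4-Methoxy-2-methylphenol is brominated ortho to the hydroxyl with N-bromosuccinimide to 2-bromo-4-methoxy-6-methylphenol F1. O-Methylation (MeI, K2CO3) gives 1-bromo-2,5-dimethoxy-3-methylbenzene F2, and Mg turns it into (2,5-dimethoxy-3-methylphenyl)magnesium bromide F3. CuI-catalysed coupling of F3 (excess) with 16 gives the aryl diol F4. Dess–Martin oxidation gives the diketone hydroquinone dimethyl ether F5, and (NH4)2Ce(NO3)6 oxidises F5 to 26.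

Step 5. The most likely failure is insufficient discrimination between the enantiotopic α-methylene protons, because the angular methyl groups change the shape on which the amide acts, and partial equilibration of the lithium enolate before silylation. The fallback is a classical resolution; it sets out from 7 and comes back at 9. LiN(i-Pr)2/Me3SiCl gives the racemic enol ether, that is 8 together with its mirror image (1R,5S)-enol ether F6. Ozonolysis as in step 6 gives 9 together with the (1S,2S)-aldehyde acid F7. The racemic acid is crystallised with one enantiomer of N,N-dimethyl-1-phenylethylamine as the N,N-dimethyl-1-phenylethylammonium salt of 9 F8 (the enantiomer used is the one that gives the less soluble salt of 9), and acidification returns 9. A tertiary amine is chosen so that the aldehyde is not condensed.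

Step 11. The most likely failure is inefficient transfer of the alkenyl group to formaldehyde, because the two aluminium alkoxides can divert n-BuLi from alanate formation; sluggish carbometalation is a lesser concern. The fallback separates the two events; it sets out from 13 and comes back at 15. After the methylalumination, alkenylalane 14 is cleaved with I2 to the (E)-alkenyl iodide F9. F9 is coupled with Bu3SnCH2OH under Pd(PPh3)4 catalysis (zerovalent palladium, Stille coupling) to give 15.

Step 13. The most likely failure is attack at the methyl-bearing γ-carbon (SN2′), twofold coupling through the bis-magnesium acetylide, or base-induced migration of the skipped enyne. The fallback replaces the Grignard reagent by a neutral copper acetylide with a silyl cap; it sets out from 16 and comes back at 17. Trimethylsilylacetylene, CuI, NaI and K2CO3 in DMF at rt give the silyl-capped enyne diol F10, and K2CO3 in MeOH removes the silyl group to give 17.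

Step 17. The most likely failure is acid-promoted cyclisation of the phenol onto the neighbouring trisubstituted alkene (chroman formation) or double-bond migration into conjugation, competing with the oxidation in the acidic aqueous medium. The fallback removes the phenol under non-acidic conditions first; it sets out from 25 and comes back at 26. PhI(OAc)2 in MeOH at 0 °C gives the 4,4-dimethoxycyclohexa-2,5-dienone (quinone monoketal) F11, and brief treatment with dilute aqueous oxalic acid hydrolyses the ketal to 26.

## Further compounds

F1 | step 16 | 2-bromo-4-methoxy-6-methylphenol | COc1cc(C)c(O)c(Br)c1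
F2 | step 16 | 1-bromo-2,5-dimethoxy-3-methylbenzene | COc1cc(C)c(OC)c(Br)c1
F3 | step 16 | (2,5-dimethoxy-3-methylphenyl)magnesium bromide | COc1cc(C)c(OC)c([Mg]Br)c1
F4 | step 16 | (E)-6-(2,5-dimethoxy-3-methylphenyl)-1-[(1R,2R)-2-(1-hydroxy-4-methylpent-3-en-1-yl)-1,2-dimethylcyclopentyl]-4-methylhex-4-en-2-ol, carbinol epimers | CC(C)=CCC(O)[C@]1(C)CCC[C@]1(C)CC(O)C/C(C)=C/Cc1cc(OC)cc(C)c1OC
F5 | step 16 | (E)-6-(2,5-dimethoxy-3-methylphenyl)-1-[(1R,2R)-1,2-dimethyl-2-(4-methylpent-3-enoyl)cyclopentyl]-4-methylhex-4-en-2-one | CC(C)=CCC(=O)[C@]1(C)CCC[C@]1(C)CC(=O)C/C(C)=C/Cc1cc(OC)cc(C)c1OC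
F6 | step 5 | (1R,5S)-1,5-dimethyl-3-(trimethylsilyloxy)bicyclo[3.3.0]oct-2-ene (mirror image of 8) | C[Si](C)(C)OC1=C[C@@]2(C)CCC[C@@]2(C)C1
F7 | step 5 | 2-[(1S,2S)-2-formyl-1,2-dimethylcyclopentyl]acetic acid (mirror image of 9) | O=C[C@@]1(C)CCC[C@@]1(C)CC(=O)O
F8 | step 5 | N,N-dimethyl-1-phenylethylammonium 2-[(1R,2R)-2-formyl-1,2-dimethylcyclopentyl]acetate (the structure does not show the hand of the amine) | O=C[C@]1(C)CCC[C@]1(C)CC(=O)[O-].CC([NH+](C)C)c1ccccc1
F9 | step 11 | (E)-1-[(1R,2R)-2-(2-hydroxy-5-iodo-4-methylpent-4-en-1-yl)-1,2-dimethylcyclopentyl]-4-methylpent-3-en-1-ol, carbinol epimers | CC(C)=CCC(O)[C@]1(C)CCC[C@]1(C)CC(O)C/C(C)=C/I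
F10 | step 13 | (E)-1-[(1R,2R)-2-(1-hydroxy-4-methylpent-3-en-1-yl)-1,2-dimethylcyclopentyl]-4-methyl-8-(trimethylsilyl)oct-4-en-7-yn-2-ol, carbinol epimers | CC(C)=CCC(O)[C@]1(C)CCC[C@]1(C)CC(O)C/C(C)=C/CC#C[Si](C)(C)C
F11 | step 17 | 2-{(E)-6-[(1R,2R)-1,2-dimethyl-2-(4-methylpent-3-enoyl)cyclopentyl]-3-methyl-5-oxohex-2-en-1-yl}-4,4-dimethoxy-6-methylcyclohexa-2,5-dien-1-one | CC(C)=CCC(=O)[C@]1(C)CCC[C@]1(C)CC(=O)C/C(C)=C/CC1=CC(OC)(OC)C=C(C)C1=O
A1 | alternative 1 | cis-anti-cis tricyclic photoadduct (dioxanone, cyclobutane and cyclopentane rings) | C[C@@]12OC(C(C)(C)C)OC(=O)[C@@H]1[C@@]1(C)CCC[C@@]21C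
A2 | alternative 1 | 2-tert-butyl-6-methyl-1,3-dioxin-4-one (one enantiomer; the hand of the acetal carbon is not shown here or in A1) | CC1=CC(=O)OC(C(C)(C)C)O1
A3 | alternative 1 | 1,2-dimethylcyclopentene | CC1=C(C)CCC1
A4 | alternative 1 | 2-[(1R,2R)-2-acetyl-1,2-dimethylcyclopentyl]acetic acid | CC(=O)[C@]1(C)CCC[C@]1(C)CC(=O)O
A5 | alternative 2 | (1R,2R)-1,2-dimethyl-2-[(E)-prop-1-enyl]cyclopentane-1-carboxylic acid | OC(=O)[C@]1(C)CCC[C@]1(C)/C=C/C
A6 | alternative 2 | (7Z,9R)-3,7,9-trimethyloxacyclonon-7-en-2-one (C-3 not defined) | O=C1O[C@H](C)/C=C(/C)CCCC1C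
A7 | alternative 3 | meso cis-1,2-dimethylcyclohex-4-ene-1,2-dicarboxylic anhydride | C[C@]12CC=CC[C@@]1(C)C(=O)OC2=O
A8 | alternative 3 | buta-1,3-diene | C=CC=C
A9 | alternative 3 | 2,3-dimethylmaleic anhydride | CC1=C(C)C(=O)OC1=O
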